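## Structural features

The target 38 is a germacranolide: a ten-membered carbocycle (C1–C10, germacrane locants throughout) fused across C6–C7 to an α-methylene-γ-butyrolactone (ring O on C6, C11 on C7, C12 the carbonyl, C13 the exocyclic methylene). The carbocycle holds two trisubstituted olefins in a 1,5-relationship: C1=C10 is Z (C14 methyl on C10), and C4=C5 is trans within the ring (C3 and C6 trans; the C15 acetoxymethyl group on C4 is cis to C6, so the CIP label is 4Z). C6 (R), C7 (R) and C8 (R) are contiguous: H6 and H7 are trans (trans-fused lactone, 6α-O, 7α-H) and the free C8 hydroxyl is β, cis to C11. The fourth centre, C2 (S), is isolated, allylic to C1=C10, and carries the angelate (2α). Four oxygens are in four different states: lactone, free secondary alcohol, primary allylic acetate, and secondary allylic (Z)-2-methylbut-2-enoate. The fragile groups are the α-methylene lactone (Michael acceptor), the angelate (Z to E isomerisation to tiglate), the two allylic esters (ionisation, acyl transfer) and the medium-ring 1,5-diene (Cope rearrangement, acid-induced transannular cyclisation). The real difficulty is closing a strained ten-membered ring with both olefin geometries defined while setting C6 and C7 next to C8. The key step exploits the array O6–C6–C7–C11(=C13), the retron of a [2,3]-Wittig shift of an O6–C13 ether across a C11=C7 olefin, together with the fact that C5 next to C6 can be carried as an alkyne carbon (C4≡C5), which acidifies C6–H and later becomes the ring-trans C4=C5 olefin bearing C15.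

## Logic of the disconnections

The route in one sentence: C6-lithiated 24 contracts by a [2,3]-Wittig shift to 26, forming C6–C7 and the ten-membered ring.

38 from 36: the C8–O bond is cut and re-formed with inversion (via 37). The key step places O8 anti to the new C6–C7 bond, which corresponds to 8α, whereas 38 is 8β. Carrying C8 as the epimer lets this centre direct the key step in its matched sense. The forward step must be a clean SN2 at a ring carbinol, and the ester it leaves must be cleaved in the presence of an acetate and an angelate.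

36 from 34 and 34 from 31: the O2–acyl bond and the O6–C12 lactone bond are cut, and C12 is taken back to the alcohol level. All acyl groups and the Michael acceptor are thus introduced after the last organometallic step. The forward steps must oxidise a primary alcohol chemoselectively in the presence of secondary ones, and acylate with angelic acid without Z to E isomerisation.

31 from 26 (through 30, 29, 28): the C4–C15 bond and the C5–H bond are cut, which returns the ring-trans olefin to the alkyne C4≡C5. The alkyne is what makes the key step regioselective, and the neighbouring C6 hydroxyl can direct a trans addition across it. The forward steps must effect a trans hydrometalation inside a ten-membered ring with the metal on C4.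

26 from 24 (key): the C6–C7 bond is cut and O6 is reconnected to C13, which moves the C11=C13 olefin to C7=C11. A strained carbocycle with two new stereocentres becomes an unstrained 13-membered ether with none. The forward step must lithiate C6 only, proceed through the trans-fused envelope, and attack one face of C7=C11.

24 from 23: the O–C13 bond is cut. The precursor is open-chain, with a propargylic alcohol and a primary allylic chloride. The forward step must favour ring closure over oligomerisation and SN2 over SN2'.

23 from 14 and 16 (through 17–22): the C7=C11 double bond and the C11–C13 bond are cut. The two oxygenated carbons on C11 are told apart by the olefination geometry: the ester (C12) is cis to C8 and the halogen, later C13, is trans. The forward olefination must give the ester-cis isomer.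

14 from 8 and 9 (through 12, 13): the C9–C10 bond is cut. C8 and its oxygen come from the chiral pool, and the C1=C10 geometry is already fixed in 8. The forward step must open the epoxide at its CH2 terminus and leave the ester untouched.

8 from 1 and 2 (through 4–7): the C1=C10 double bond and the C3–C4 bond are cut. C2 comes from the chiral pool, and C4–C6 come as a protected propargyl alcohol. The forward steps must open the epoxide regioselectively and give the Z-iodoalkene.

## Other disconnections considered

Alternative 1: Cut C6–C7 and O6–C12 together. The forward key step would be an intramolecular Nozaki–Hiyama–Kishi (Barbier-type) allylation of the aldehyde–allylic bromide A1, closing the ring and, after lactonisation, giving the methylene lactone directly. This is the first plan that comes to mind. It is set aside for three reasons: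
- The ten-membered ring would be closed end-to-end at its most congested bond, against the full strain and entropy of the ring, whereas the contraction of 24 pays only the difference between a 13- and a 10-membered ring.
- The C6/C7 pair would arise from the folding of a flexible chain rather than from a five-membered transition state.
- A1 contains an enal whose geometry (C6 cis to C15) is labile; in the chosen plan this olefin is made last, from an alkyne, under the control of O6.

The step counts are comparable.

Alternative 2: Cut C1=C10. The forward key step would be ring-closing metathesis of the diene lactone A2. Nothing in the mechanism would control the Z geometry of a trisubstituted olefin formed in a ten-membered ring, and such closures compete poorly with dimerisation. A2 also offers the catalyst a 1,1-disubstituted methylene lactone and an angelate olefin. The C6–C7–C8 triad would still have to be built separately.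

Alternative 3: Insert SO2 between C1 and C10 and delete it. The forward key step would be a Ramberg–Bäcklund contraction of the 11-membered sulfone A3, made by double S-alkylation. The α-sulfonyl carbanion at C1 would be β to O2 and would be expected to eliminate. The strong base is incompatible with the lactone and the esters, so all acylations would have to follow. The mechanism does not enforce the Z geometry of a trisubstituted olefin in this ring, and the sulfur deletion leaves the C6/C7 problem untouched.

Key step: step 17

Assumption: locants are germacrane locants (also for open-chain and 13-membered intermediates), α/β refer to the usual germacranolide drawing with H-7 α, and 1 is taken as a catalogue compound. Abbreviations: TBS = tert-butyldimethylsilyl, TIPS = triisopropylsilyl, PMB = 4-methoxybenzyl, Tr = trityl.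

## Steps

Step 1
Reactants: 1 4-methoxybenzyl propargyl ether; 2 (S)-glycidyl trityl ether
Product: 4 (2S)-6-(PMBO)-1-(TrO)hex-4-yn-2-ol, via lithium acetylide 3 (not isolated)
Conditions: n-BuLi, THF, −78 °C; BF3·OEt2; then 2, −78 °C
Reagents that add atoms: none
Why: The lithium acetylide with BF3·OEt2 opens the terminal epoxide at its CH2 carbon (BF3-promoted alkynylation of epoxides), forming C3–C4 and carrying the stereocentre of 2 over unchanged as C2 (S).

Step 2
Reactants: 4 (2S)-6-(PMBO)-1-(TrO)hex-4-yn-2-ol
Product: 5 TBS ether of 4 at O2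
Conditions: TBSCl, imidazole, DMF, rt
Reagents that add atoms: tert-butyldimethylsilyl chloride CC(C)(C)[Si](C)(C)Cl
Why: Standard silylation of a secondary alcohol; the O2 TBS ether shields O2 during the C1 oxidation and lasts until step 21.

Step 3
Reactants: 5 TBS ether of 4
Product: 6 (2S)-2-(TBSO)-6-(PMBO)hex-4-yn-1-ol
Conditions: CSA (cat.), MeOH/CH2Cl2, 0 °C
Reagents that add atoms: none
Why: Acid-catalysed methanolysis removes the trityl ether (stabilised cation) much faster than a secondary TBS or a PMB ether, freeing only the C1 hydroxyl.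

Step 4
Reactants: 6 (2S)-2-(TBSO)-6-(PMBO)hex-4-yn-1-ol
Product: 7 (2S)-2-(TBSO)-6-(PMBO)hex-4-ynal
Conditions: Dess–Martin periodinane, NaHCO3, CH2Cl2, 0 °C to rt
Reagents that add atoms: none
Why: Buffered Dess–Martin oxidation gives the α-silyloxy aldehyde without epimerisation; it is used at once.

Step 5
Reactants: 7 (2S)-2-(TBSO)-6-(PMBO)hex-4-ynal
Product: 8 (2Z,4S)-4-(TBSO)-2-iodo-8-(PMBO)oct-2-en-6-yne
Conditions: EtPPh3I, n-BuLi, THF; I2, −78 °C; NaHMDS, −20 °C; then 7, −78 °C to rt
Reagents that add atoms: ethyltriphenylphosphonium iodide CC[P+](c1ccccc1)(c1ccccc1)c1ccccc1.[I-]; iodine II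
Why: Stork–Zhao-type iodo-olefination: the α-iodo ylide adds under kinetic control to give the Z-iodoalkene (I cis to C2, methyl trans), which fixes the C1=C10 geometry of the target; C2 is not touched at −78 °C.

Step 6
Reactants: 8 (2Z,4S)-4-(TBSO)-2-iodo-8-(PMBO)oct-2-en-6-yne; 9 methyl (S)-glycidate
Product: 12 methyl (2S,4Z,6S)-6-(TBSO)-2-hydroxy-10-(PMBO)-4-methyldec-4-en-8-ynoate, via alkenyllithium 10 (not isolated), via alkenylmagnesium bromide 11 (not isolated)
Conditions: t-BuLi (2 equiv), Et2O, −78 °C; MgBr2·OEt2; CuI (10 mol%), then 9, THF, −40 to −20 °C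
Reagents that add atoms: none
Why: Iodine–lithium exchange with retention, transmetalation to the Grignard and copper-catalysed SN2 opening of the glycidate at its CH2 terminus form C9–C10 and deliver C8 with the configuration of 9, (8S), i.e. O8 α, the epimer the key step needs; the ester is spared at −40 °C.

Step 7
Reactants: 12 hydroxy ester
Product: 13 TIPS ether of 12 at O8
Conditions: TIPSOTf, 2,6-lutidine, CH2Cl2, 0 °C
Reagents that add atoms: triisopropylsilyl triflate CC(C)[Si](OS(=O)(=O)C(F)(F)F)(C(C)C)C(C)C
Why: Silyl triflate silylation of a hindered α-hydroxy ester; TIPS is the most robust of the three silyl groups and is the last to be removed (step 24).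

Step 8
Reactants: 13 TIPS ether of 12
Product: 14 (2S,4Z,6S)-6-(TBSO)-10-(PMBO)-4-methyl-2-(TIPSO)dec-4-en-8-ynal
Conditions: DIBAL-H (1.1 equiv), CH2Cl2, −78 °C; Rochelle salt
Reagents that add atoms: none
Why: DIBAL-H at −78 °C stops at the aldehyde through the stable tetrahedral intermediate of an α-silyloxy ester; C8 does not epimerise under these conditions.

Step 9
Reactants: 15 methyl bis(2,2,2-trifluoroethyl)phosphonoacetate
Product: 16 methyl 2-bromo-2-[bis(2,2,2-trifluoroethoxy)phosphoryl]acetate
Conditions: NaH (1.0 equiv), THF, 0 °C; NBS, −78 to 0 °C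
Reagents that add atoms: N-bromosuccinimide O=C1CCC(=O)N1Br
Why: α-Bromination of the stabilised sodium phosphonate carbanion with one equivalent of NBS gives the bromophosphonate (racemic; its configuration is irrelevant).

Step 10
Reactants: 14 aldehyde; 16 bromophosphonate
Product: 17 methyl (2E,4S,6Z,8S)-2-bromo-8-(TBSO)-6-methyl-12-(PMBO)-4-(TIPSO)dodeca-2,6-dien-10-ynoate
Conditions: 16, t-BuOK, 18-crown-6, THF, −78 °C; then 14
Reagents that add atoms: none
Why: Still–Gennari-type Horner–Wadsworth–Emmons olefination with the electron-poor bis(trifluoroethyl) phosphonate is kinetically cis-selective for ester against aldehyde residue, so the ester (C12) ends cis to C8 and bromine trans to it ((E)-α-bromoacrylate).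

Step 11
Reactants: 17 α-bromo enoate
Product: 18 methyl (2Z,4S,6Z,8S)-2-(hydroxymethyl)-8-(TBSO)-6-methyl-12-(PMBO)-4-(TIPSO)dodeca-2,6-dien-10-ynoate
Conditions: Bu3SnCH2OH, Pd(PPh3)4 (5 mol%), dioxane, 90 °C
Reagents that add atoms: (tributylstannyl)methanol CCCC[Sn](CO)(CCCC)CCCC
Why: Stille coupling of the activated α-bromo enoate transfers the hydroxymethyl group with retention of olefin geometry, placing C13 trans to C8 on C11.

Step 12
Reactants: 18 hydroxymethyl enoate
Product: 20 methyl (2E,4S,6Z,8S)-2-(chloromethyl)-8-(TBSO)-6-methyl-12-(PMBO)-4-(TIPSO)dodeca-2,6-dien-10-ynoate, via allylic mesylate 19 (not isolated)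
Conditions: MsCl, Et3N, CH2Cl2, −20 °C; then LiCl, DMF, 0 °C to rt
Reagents that add atoms: methanesulfonyl chloride CS(=O)(=O)Cl (in 19 only); lithium chloride [Li+].[Cl-]
Why: Mesylation and in situ SN2 displacement by chloride give the primary allylic chloride; attack at C13 is favoured over SN2' at the hindered C7, so the olefin geometry is kept.

Step 13
Reactants: 20 chloromethyl enoate
Product: 21 (2E,4S,6Z,8S)-2-(chloromethyl)-8-(TBSO)-6-methyl-12-(PMBO)-4-(TIPSO)dodeca-2,6-dien-10-yn-1-ol
Conditions: DIBAL-H (2.2 equiv), CH2Cl2, −78 °C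
Reagents that add atoms: none
Why: 1,2-Reduction of the conjugated ester to the allylic alcohol (C12–OH) at −78 °C, a temperature at which the allylic chloride is not displaced.

Step 14
Reactants: 21 allylic alcohol
Product: 22 TBS ether of 21 at O12
Conditions: TBSCl, imidazole, CH2Cl2, 0 °C
Reagents that add atoms: tert-butyldimethylsilyl chloride CC(C)(C)[Si](C)(C)Cl
Why: Silylation of the primary allylic alcohol differentiates C12 (silyl ether) from C13 (chloride) and is stable to the bases of steps 16 and 17.

Step 15
Reactants: 22 PMB ether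
Product: 23 seco alcohol (C6–OH free; C13–Cl; O2-TBS; O8-TIPS; O12-TBS)
Conditions: DDQ, CH2Cl2/pH 7 buffer, 0 °C to rt
Reagents that add atoms: none
Why: Oxidative PMB cleavage (benzylic hydride abstraction, then hydrolysis) is orthogonal to the three silyl ethers and the allylic chloride and frees the propargylic C6 hydroxyl.

Step 16
Reactants: 23 seco alcohol
Product: 24 13-membered cyclic ether (O bridging C6 and C13; C4≡C5; 1(10)Z; C8 and C13 trans on C7=C11; 2S,8S)
Conditions: NaH, Bu4NI (cat.), THF, 0.003 M, slow addition, 45 °C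
Reagents that add atoms: none
Why: Intramolecular Williamson etherification at high dilution: the propargylic alkoxide displaces the primary allylic chloride (SN2, iodide catalysis) to close the strain-free 13-membered ether; SN2' at the substituted C7 is disfavoured and no stereo element is touched.

Step 17
Reactants: 24 13-membered cyclic ether
Product: 26 2α-(TBSO)-8α-(TIPSO)-12-(TBSO)-germacra-1(10)Z,11(13)-dien-4-yn-6α-ol, via C6-lithiated ether 25 (not isolated)
Conditions: n-BuLi (1.3 equiv), THF–pentane, −78 to −30 °C; aq NH4Cl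
Reagents that add atoms: none
Why: n-BuLi removes a C6 proton, the only one that is both α to the ether oxygen and propargylic (C4≡C5), so lithiation at C13 or C3 should not compete. The α-oxy propargyl anion 25 then undergoes a concerted, suprafacial [2,3]-Wittig shift through a five-membered envelope transition state (C6–O–C13–C11=C7): C6–C7 forms, O–C13 breaks and C11=C13 becomes the exocyclic methylene; the closest known reaction type is the [2,3]-Wittig ring contraction of 13-membered propargylic allylic ethers to cyclodecenynols. The ten-membered ring is therefore closed by contraction (O, C13 and C11 leave the ring of the unstrained ether), not by end-to-end cyclisation, and formation of the alkoxide makes the step irreversible. C6 relative to C7: with the ring-trans C7=C11 olefin the alkynyl group sits exo on the envelope (endo it would clash with the C12 CH2OTBS group on C11), a trans-fused bicyclic transition state that gives the anti pair (6α-OH, 7α-H). C7 relative to C8: allylic 1,3-strain with the cis CH2OTBS group holds H8 in the olefin plane, C9 must lie on the face attacked by the tethered carbanion, and the C8–OTIPS bond is therefore anti to the forming bond, which is also the stereoelectronically preferred arrangement for nucleophilic attack next to an allylic C–O bond. With (8S) this puts C6 on the face that gives the C7 configuration of the target, which is why O8 is carried as the α epimer and inverted in step 25. The step needs three selectivities (site of lithiation, anti, facial) and they are secured by the alkyne, by the olefin geometry set in step 10 and by the C8 centre taken from 9.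

Step 18
Reactants: 26 cyclodecenynol
Product: 28 4-iodo-15-nor-2α-(TBSO)-8α-(TIPSO)-12-(TBSO)-germacra-1(10)Z,4,11(13)-trien-6α-ol (C3 and C6 trans on C4=C5), via cyclic alkenylalanate 27 (not isolated)
Conditions: Red-Al, THF, 0 °C to rt; then I2, THF, −78 °C
Reagents that add atoms: iodine II
Why: Hydroxyl-directed trans-hydroalumination of the propargylic alcohol: the C6 alkoxide binds aluminium, hydride goes to C5 and aluminium ends on C4 in the five-membered oxa-alanate 27; iodinolysis with retention puts iodine on C4 cis to C6 and leaves C3 and C6 trans, the ring-trans C4=C5 geometry of the target.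

Step 19
Reactants: 28 alkenyl iodide
Product: 29 2α-(TBSO)-8α-(TIPSO)-12-(TBSO)-germacra-1(10)Z,4,11(13)-triene-6α,15-diol
Conditions: Bu3SnCH2OH, Pd2(dba)3 (cat.), AsPh3, CuI, NMP, 45 °C
Reagents that add atoms: (tributylstannyl)methanol CCCC[Sn](CO)(CCCC)CCCC
Why: Copper-assisted Stille hydroxymethylation with retention installs C15 on C4 at a temperature below that at which the 1,5-diene would be expected to undergo Cope rearrangement.

Step 20
Reactants: 29 6α,15-diol
Product: 30 15-acetate of 29
Conditions: Ac2O, 2,4,6-collidine, CH2Cl2, −20 °C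
Reagents that add atoms: acetic anhydride CC(=O)OC(C)=O
Why: Kinetic acylation: the primary allylic C15 hydroxyl is acetylated with a weak base at low temperature while the hindered secondary C6 hydroxyl stays free for the lactonisation.

Step 21
Reactants: 30 15-acetate
Product: 31 15-acetoxy-8α-(TIPSO)-germacra-1(10)Z,4,11(13)-triene-2α,6α,12-triol
Conditions: HF·pyridine, pyridine, THF, 0 °C to rt
Reagents that add atoms: none
Why: Buffered HF·pyridine cleaves the primary (O12) and the less hindered secondary (O2) TBS ethers much faster than the secondary TIPS ether on O8, which keeps O8 out of the lactonisation.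

Step 22
Reactants: 31 triol
Product: 34 15-acetoxy-2α-hydroxy-8α-(TIPSO)-germacra-1(10)Z,4,11(13)-trien-6α,12-olide, via enal 32 (not isolated), via lactol 33 (not isolated)
Conditions: TEMPO (cat.), PhI(OAc)2, CH2Cl2, rt
Reagents that add atoms: none
Why: TEMPO/PhI(OAc)2 oxidises the primary allylic alcohol selectively to the enal, which is trapped by the C6 hydroxyl as the lactol and oxidised again to the α-methylene lactone; secondary alcohols (C2, C6) react much more slowly with the oxoammonium ion, and the trans ring fusion follows from C6 and C7.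

Step 23
Reactants: 34 hydroxy lactone
Product: 35 2α-angelate of 34
Conditions: angelic acid, 2,4,6-trichlorobenzoyl chloride, Et3N, toluene, rt; then 34, 75 °C
Reagents that add atoms: angelic acid C/C=C(/C)C(=O)O
Why: Yamaguchi-type acylation with the preformed mixed anhydride and no nucleophilic catalyst esterifies the only free hydroxyl (C2) with retention at C2 and avoids the addition–elimination pathway that turns angelate into tiglate.

Step 24
Reactants: 35 angelate
Product: 36 15-acetoxy-2α-angeloyloxy-8α-hydroxy-germacra-1(10)Z,4,11(13)-trien-6α,12-olide (C8 epimer of the target)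
Conditions: HF·pyridine, THF, rt
Reagents that add atoms: none
Why: Fluoride-mediated cleavage of the remaining TIPS ether under mildly acidic conditions that leave the three esters and the methylene lactone intact.

Step 25
Reactants: 36 8α-alcohol
Product: 37 8β-chloroacetate
Conditions: ClCH2CO2H, PPh3, DIAD (betaine preformed), toluene, 0 °C to rt
Reagents that add atoms: chloroacetic acid OC(=O)CCl
Why: Mitsunobu reaction: the C8 alkoxyphosphonium ion is displaced by chloroacetate in an SN2 step, inverting C8 to (R) (O8 β); the acidic nucleophile suits a hindered secondary alcohol, and preforming the betaine keeps free phosphine away from the methylene lactone.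

Step 26
Reactants: 37 8β-chloroacetate
Product: 38 15-acetoxy-2α-angeloyloxy-8β-hydroxy-germacra-1(10)Z,4,11(13)-trien-6α,12-olide (target)
Conditions: thiourea, NaHCO3, EtOH/THF, rt
Reagents that add atoms: none
Why: Thiourea is S-alkylated by the α-chloro ester and the isothiouronium ion cyclises onto the ester carbonyl, releasing the C8 alcohol under near-neutral conditions; acetate, angelate and lactone lack the activating chloride and should not be cleaved.

## Compound list

1 | 4-methoxybenzyl propargyl ether | C#CCOCc1ccc(OC)cc1 | starting material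
2 | (S)-glycidyl trityl ether | C1[C@H](O1)COC(c2ccccc2)(c3ccccc3)c4ccccc4 | starting material
3 | lithium acetylide of 1 | [Li]C#CCOCc1ccc(OC)cc1 | intermediate (not isolated)
4 | (2S)-6-(4-methoxybenzyloxy)-1-(trityloxy)hex-4-yn-2-ol | COc1ccc(COCC#CC[C@H](O)COC(c2ccccc2)(c3ccccc3)c4ccccc4)cc1 | intermediate
5 | (2S)-2-(TBSO)-6-(PMBO)-1-(TrO)hex-4-yne | COc1ccc(COCC#CC[C@H](O[Si](C)(C)C(C)(C)C)COC(c2ccccc2)(c3ccccc3)c4ccccc4)cc1 | intermediate
6 | (2S)-2-(TBSO)-6-(PMBO)hex-4-yn-1-ol | COc1ccc(COCC#CC[C@H](O[Si](C)(C)C(C)(C)C)CO)cc1 | intermediate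
7 | (2S)-2-(TBSO)-6-(PMBO)hex-4-ynal | COc1ccc(COCC#CC[C@H](O[Si](C)(C)C(C)(C)C)C=O)cc1 | intermediate
8 | (2Z,4S)-4-(TBSO)-2-iodo-8-(PMBO)oct-2-en-6-yne | COc1ccc(COCC#CC[C@H](O[Si](C)(C)C(C)(C)C)/C=C(/C)I)cc1 | intermediate
9 | methyl (S)-glycidate | COC(=O)[C@@H]1CO1 | starting material
10 | alkenyllithium from 8 (Li in place of I) | COc1ccc(COCC#CC[C@H](O[Si](C)(C)C(C)(C)C)/C=C(/C)[Li])cc1 | intermediate (not isolated)
11 | alkenylmagnesium bromide from 10 | COc1ccc(COCC#CC[C@H](O[Si](C)(C)C(C)(C)C)/C=C(/C)[Mg]Br)cc1 | intermediate (not isolated)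
12 | methyl (2S,4Z,6S)-6-(TBSO)-2-hydroxy-10-(PMBO)-4-methyldec-4-en-8-ynoate | COc1ccc(COCC#CC[C@H](O[Si](C)(C)C(C)(C)C)/C=C(/C)C[C@H](O)C(=O)OC)cc1 | intermediate
13 | methyl (2S,4Z,6S)-6-(TBSO)-10-(PMBO)-4-methyl-2-(TIPSO)dec-4-en-8-ynoate | COc1ccc(COCC#CC[C@H](O[Si](C)(C)C(C)(C)C)/C=C(/C)C[C@H](O[Si](C(C)C)(C(C)C)C(C)C)C(=O)OC)cc1 | intermediate
14 | (2S,4Z,6S)-6-(TBSO)-10-(PMBO)-4-methyl-2-(TIPSO)dec-4-en-8-ynal | COc1ccc(COCC#CC[C@H](O[Si](C)(C)C(C)(C)C)/C=C(/C)C[C@H](O[Si](C(C)C)(C(C)C)C(C)C)C=O)cc1 | intermediate
15 | methyl bis(2,2,2-trifluoroethyl)phosphonoacetate | COC(=O)CP(=O)(OCC(F)(F)F)OCC(F)(F)F | starting material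
16 | methyl 2-bromo-2-[bis(2,2,2-trifluoroethoxy)phosphoryl]acetate (racemic) | COC(=O)C(Br)P(=O)(OCC(F)(F)F)OCC(F)(F)F | intermediate
17 | methyl (2E,4S,6Z,8S)-2-bromo-8-(TBSO)-6-methyl-12-(PMBO)-4-(TIPSO)dodeca-2,6-dien-10-ynoate | COc1ccc(COCC#CC[C@H](O[Si](C)(C)C(C)(C)C)/C=C(/C)C[C@H](O[Si](C(C)C)(C(C)C)C(C)C)/C=C(/Br)C(=O)OC)cc1 | intermediate
18 | methyl (2Z,4S,6Z,8S)-2-(hydroxymethyl)-8-(TBSO)-6-methyl-12-(PMBO)-4-(TIPSO)dodeca-2,6-dien-10-ynoate | COc1ccc(COCC#CC[C@H](O[Si](C)(C)C(C)(C)C)/C=C(/C)C[C@H](O[Si](C(C)C)(C(C)C)C(C)C)/C=C(/CO)C(=O)OC)cc1 | intermediate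
19 | mesylate of 18 | COc1ccc(COCC#CC[C@H](O[Si](C)(C)C(C)(C)C)/C=C(/C)C[C@H](O[Si](C(C)C)(C(C)C)C(C)C)/C=C(/COS(C)(=O)=O)C(=O)OC)cc1 | intermediate (not isolated)
20 | methyl (2E,4S,6Z,8S)-2-(chloromethyl)-8-(TBSO)-6-methyl-12-(PMBO)-4-(TIPSO)dodeca-2,6-dien-10-ynoate | COc1ccc(COCC#CC[C@H](O[Si](C)(C)C(C)(C)C)/C=C(/C)C[C@H](O[Si](C(C)C)(C(C)C)C(C)C)/C=C(/CCl)C(=O)OC)cc1 | intermediate
21 | (2E,4S,6Z,8S)-2-(chloromethyl)-8-(TBSO)-6-methyl-12-(PMBO)-4-(TIPSO)dodeca-2,6-dien-10-yn-1-ol | COc1ccc(COCC#CC[C@H](O[Si](C)(C)C(C)(C)C)/C=C(/C)C[C@H](O[Si](C(C)C)(C(C)C)C(C)C)/C=C(/CCl)CO)cc1 | intermediate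
22 | 1-O-TBS ether of 21 | COc1ccc(COCC#CC[C@H](O[Si](C)(C)C(C)(C)C)/C=C(/C)C[C@H](O[Si](C(C)C)(C(C)C)C(C)C)/C=C(/CCl)CO[Si](C)(C)C(C)(C)C)cc1 | intermediate
23 | seco alcohol: (2E,4S,6Z,8S)-1,8-bis(TBSO)-2-(chloromethyl)-6-methyl-4-(TIPSO)dodeca-2,6-dien-10-yn-12-ol | OCC#CC[C@H](O[Si](C)(C)C(C)(C)C)/C=C(/C)C[C@H](O[Si](C(C)C)(C(C)C)C(C)C)/C=C(/CCl)CO[Si](C)(C)C(C)(C)C | intermediate
24 | 13-membered ether: O bridges C6 and C13; C4≡C5; (1(10)Z); C8 and C13 trans on C7=C11; 2S-OTBS, 8S-OTIPS, 12-OTBS | O1CC#CC[C@H](O[Si](C)(C)C(C)(C)C)/C=C(/C)C[C@H](O[Si](C(C)C)(C(C)C)C(C)C)/C=C(/C1)CO[Si](C)(C)C(C)(C)C | intermediate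
25 | C6-lithiated 24 | O1C([Li])C#CC[C@H](O[Si](C)(C)C(C)(C)C)/C=C(/C)C[C@H](O[Si](C(C)C)(C(C)C)C(C)C)/C=C(/C1)CO[Si](C)(C)C(C)(C)C | intermediate (not isolated)
26 | 2α-(TBSO)-8α-(TIPSO)-12-(TBSO)-germacra-1(10)Z,11(13)-dien-4-yn-6α-ol (6,7-anti; 7α-H) | O[C@@H]1C#CC[C@H](O[Si](C)(C)C(C)(C)C)/C=C(/C)C[C@H](O[Si](C(C)C)(C(C)C)C(C)C)[C@H]1C(=C)CO[Si](C)(C)C(C)(C)C | intermediate
27 | sodium oxa-alanate: Al bridges O6 and C4, two 2-methoxyethoxy groups on Al | [Na+].COCCO[Al-]1(OCCOC)O[C@@H]2/C=C1/C[C@H](O[Si](C)(C)C(C)(C)C)/C=C(/C)C[C@H](O[Si](C(C)C)(C(C)C)C(C)C)[C@H]2C(=C)CO[Si](C)(C)C(C)(C)C | intermediate (not isolated)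
28 | 4-iodo-15-nor-2α-(TBSO)-8α-(TIPSO)-12-(TBSO)-germacra-1(10)Z,4,11(13)-trien-6α-ol (ring-trans C4=C5, I cis to C6) | O[C@@H]1/C=C(\I)C[C@H](O[Si](C)(C)C(C)(C)C)/C=C(/C)C[C@H](O[Si](C(C)C)(C(C)C)C(C)C)[C@H]1C(=C)CO[Si](C)(C)C(C)(C)C | intermediate
29 | 2α-(TBSO)-8α-(TIPSO)-12-(TBSO)-germacra-1(10)Z,4,11(13)-triene-6α,15-diol | O[C@@H]1/C=C(\CO)C[C@H](O[Si](C)(C)C(C)(C)C)/C=C(/C)C[C@H](O[Si](C(C)C)(C(C)C)C(C)C)[C@H]1C(=C)CO[Si](C)(C)C(C)(C)C | intermediate
30 | 15-acetate of 29 | O[C@@H]1/C=C(\COC(C)=O)C[C@H](O[Si](C)(C)C(C)(C)C)/C=C(/C)C[C@H](O[Si](C(C)C)(C(C)C)C(C)C)[C@H]1C(=C)CO[Si](C)(C)C(C)(C)C | intermediate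
31 | 15-acetoxy-8α-(TIPSO)-germacra-1(10)Z,4,11(13)-triene-2α,6α,12-triol | O[C@@H]1/C=C(\COC(C)=O)C[C@H](O)/C=C(/C)C[C@H](O[Si](C(C)C)(C(C)C)C(C)C)[C@H]1C(=C)CO | intermediate
32 | 12-al of 31 | O[C@@H]1/C=C(\COC(C)=O)C[C@H](O)/C=C(/C)C[C@H](O[Si](C(C)C)(C(C)C)C(C)C)[C@H]1C(=C)C=O | intermediate (not isolated)
33 | 6α,12-lactol of 32 | C=C1C(O)O[C@@H]2/C=C(\COC(C)=O)C[C@H](O)/C=C(/C)C[C@H](O[Si](C(C)C)(C(C)C)C(C)C)[C@@H]12 | intermediate (not isolated)
34 | 15-acetoxy-2α-hydroxy-8α-(TIPSO)-germacra-1(10)Z,4,11(13)-trien-6α,12-olide | C=C1C(=O)O[C@@H]2/C=C(\COC(C)=O)C[C@H](O)/C=C(/C)C[C@H](O[Si](C(C)C)(C(C)C)C(C)C)[C@@H]12 | intermediate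
35 | 15-acetoxy-2α-angeloyloxy-8α-(TIPSO)-germacra-1(10)Z,4,11(13)-trien-6α,12-olide | C=C1C(=O)O[C@@H]2/C=C(\COC(C)=O)C[C@H](OC(=O)/C(C)=C\C)/C=C(/C)C[C@H](O[Si](C(C)C)(C(C)C)C(C)C)[C@@H]12 | intermediate
36 | 15-acetoxy-2α-angeloyloxy-8α-hydroxy-germacra-1(10)Z,4,11(13)-trien-6α,12-olide (8-epimer of the target) | C=C1C(=O)O[C@@H]2/C=C(\COC(C)=O)C[C@H](OC(=O)/C(C)=C\C)/C=C(/C)C[C@H](O)[C@@H]12 | intermediate
37 | 8β-chloroacetate (C8 inverted) | C=C1C(=O)O[C@@H]2/C=C(\COC(C)=O)C[C@H](OC(=O)/C(C)=C\C)/C=C(/C)C[C@@H](OC(=O)CCl)[C@@H]12 | intermediate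
38 | CNP0129394.1: (2S,6R,7R,8R)-15-acetoxy-2α-angeloyloxy-8β-hydroxy-germacra-1(10)Z,4,11(13)-trien-6α,12-olide | C=C1C(=O)O[C@@H]2/C=C(\COC(C)=O)C[C@H](OC(=O)/C(C)=C\C)/C=C(/C)C[C@@H](O)[C@@H]12 | target

## Step count and least certain steps

Total step count: 26. Longest linear sequence: 25 steps (steps 1–8 and 10–26; step 9 prepares reagent 16).

Step 17 (key step). The most likely failure is erosion of the anti (C6/C7) selectivity, possibly with a competing [1,2]-shift. The trans-fused envelope has to span C5 to C8 with a short tether that contains the Z olefin, so the cis-fused arrangement may become competitive. The facial sense at C7 rests on two effects that reinforce each other and is the lesser risk. The fallback replaces sigmatropic control at C6 by reagent control. It sets out from crude 26, whatever its purity at C6. Dess–Martin oxidation of the propargylic alcohol should give the ynone F1. Base-free asymmetric transfer hydrogenation (Ru(p-cymene)[(S,S)-TsDPEN], i-PrOH) is expected, by analogy with simple alkynyl ketones, to give the (6S) propargylic alcohol. It comes back at 26.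

Step 16. The most likely failure is oligomerisation by intermolecular etherification, or base-induced isomerisation of the propargylic alkoxide, because the 13-membered closure is slow even at high dilution. The fallback does without the cyclic ether and closes the carbocycle directly at C6–C7, which also bypasses step 17. It sets out from 23. MnO2 oxidation should give the ynal F2. A Nozaki–Hiyama–Kishi allylation (CrCl2, cat. LiI, THF, high dilution) should then add the allylchromium species through its γ-carbon C7 to the aldehyde; the usual anti preference of the chair transition state applies, and the facial sense would have to be established. It comes back at 26.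

Step 18. The most likely failure is incomplete or regio-unselective hydroalumination, because the ring must accommodate a trans olefin inside an oxa-alanate; desilylation by the aluminate is a lesser concern. The fallback uses a catalytic trans addition instead. It sets out from 26. Ruthenium-catalysed trans-hydrosilylation ([Cp*Ru(MeCN)3]PF6, Et3SiH), which places silicon distal to a propargylic hydroxyl, should give the alkenylsilane F3. Iododesilylation with retention (NIS, hexafluoroisopropanol) then gives the iodide. It comes back at 28.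

Step 5. The most likely failure is low Z selectivity and low yield, through loss of iodine from the ylide and partial epimerisation of the α-silyloxy aldehyde. The fallback builds the olefin by stereoselective cross-coupling. It sets out from 7. Corey–Fuchs olefination (CBr4, PPh3) gives the 1,1-dibromoalkene F4. A trans-selective Negishi monomethylation (MeZnCl, Pd catalyst) replaces the bromine trans to C2 and gives the (Z)-2-bromoalkene F5. Bromine–lithium exchange under the conditions of step 6 gives the same alkenyllithium. It comes back at 10, and hence at 12.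

Step 25. The most likely failure is elimination towards C9 or C7 in place of substitution, or conjugate addition of phosphine to the methylene lactone. Step 26 then adds the risk of thiourea adding to the same acceptor. The fallback avoids both the phosphine and the ester cleavage. It sets out from 36. Tf2O and pyridine at −30 °C give the C8 triflate F6. A Lattrell–Dax-type displacement with Bu4NNO2 gives the inverted nitrite ester F7, which hydrolyses on work-up. It comes back at 38.

## Further compounds

F1 | step 17 | ynone (C6 ketone of 26) | O=C1C#CC[C@H](O[Si](C)(C)C(C)(C)C)/C=C(/C)C[C@H](O[Si](C(C)C)(C(C)C)C(C)C)[C@H]1C(=C)CO[Si](C)(C)C(C)(C)C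
F2 | step 16 | ynal (C6 aldehyde of 23) | O=CC#CC[C@H](O[Si](C)(C)C(C)(C)C)/C=C(/C)C[C@H](O[Si](C(C)C)(C(C)C)C(C)C)/C=C(/CCl)CO[Si](C)(C)C(C)(C)C
F3 | step 18 | C4-triethylsilyl alkene (Si cis to C6, ring-trans C4=C5) | O[C@@H]1/C=C(\[Si](CC)(CC)CC)C[C@H](O[Si](C)(C)C(C)(C)C)/C=C(/C)C[C@H](O[Si](C(C)C)(C(C)C)C(C)C)[C@H]1C(=C)CO[Si](C)(C)C(C)(C)C
F4 | step 5 | (3S)-1,1-dibromo-3-(TBSO)-7-(PMBO)hept-1-en-5-yne | COc1ccc(COCC#CC[C@H](O[Si](C)(C)C(C)(C)C)C=C(Br)Br)cc1
F5 | step 5 | (2Z,4S)-2-bromo-4-(TBSO)-8-(PMBO)oct-2-en-6-yne | COc1ccc(COCC#CC[C@H](O[Si](C)(C)C(C)(C)C)/C=C(/C)Br)cc1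
F6 | step 25 | 8α-triflate of 36 | C=C1C(=O)O[C@@H]2/C=C(\COC(C)=O)C[C@H](OC(=O)/C(C)=C\C)/C=C(/C)C[C@H](OS(=O)(=O)C(F)(F)F)[C@@H]12
F7 | step 25 | 8β-nitrite ester | C=C1C(=O)O[C@@H]2/C=C(\COC(C)=O)C[C@H](OC(=O)/C(C)=C\C)/C=C(/C)C[C@@H](ON=O)[C@@H]12
A1 | alternative 1 | open-chain C6 aldehyde with C13 allylic bromide (methyl 2-(bromomethyl)enoate) | O=C/C=C(\COC(C)=O)C[C@H](O[Si](C)(C)C(C)(C)C)/C=C(/C)C[C@@H](O[Si](C)(C)C(C)(C)C)/C=C(/CBr)C(=O)OC
A2 | alternative 2 | 1,10-seco diene lactone (vinyl on C2, isopropenyl on C9, O8-triethylsilyl) | C=C1C(=O)O[C@H](/C=C(\COC(C)=O)C[C@H](OC(=O)/C(C)=C\C)C=C)[C@H]1[C@H](O[Si](CC)(CC)CC)CC(C)=C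
A3 | alternative 3 | 11-membered cyclic sulfone (SO2 between C1 and C10; O2 and O8 as TBS ethers) | C=C1C(=O)O[C@@H]2/C=C(\COC(C)=O)C[C@H](O[Si](C)(C)C(C)(C)C)CS(=O)(=O)C(C)C[C@@H](O[Si](C)(C)C(C)(C)C)[C@@H]12
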